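**Retrosynthetic overview**

1. Ring numbering used throughout: C1 ring ketone, C2 acyl-bearing carbon, C3 enol carbon, C4 mono-prenyl carbon, C5 second enol carbon, C6 gem-diprenyl carbon. Helilupolone comes from its 3,5-di-O-ethyl ether by enol ether hydrolysis, and the side-chain ketone from a silyl-protected carbinol.
2. Key disconnection: C1–C2 and C3–C4 are cut together. C4–C5–C6–C1 come from a strained 3-ethoxy-2,4,4-triprenylcyclobutenone (with a temporary C1–C4 bond), and C2–C3 plus the side chain from an ethyl ynol ether. Forward: thermal 4π opening, ketene/ynol ether [2+2], 4π opening, 6π closure.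
3. Enabling feature: the six-membered ring is a 1,3,5-trioxygenated carbocycle in which the oxygen-bearing C1, C3 and C5 alternate with the carbon-substituted C2, C4 and C6, and C6 is a quaternary sp3 carbon. The ring is therefore a blocked 3,5-dioxygenated cyclohexa-2,4-dienone, the arrested product of a vinylketene benzannulation that cannot go on to a phenol.
4. The cyclobutenone comes from a [2+2] of diprenylketene (diethyl malonate + prenyl bromide) with 1-ethoxy-5-methylhex-4-en-1-yne. Both ynol ethers come from ethoxyacetylene (with prenyl bromide or with 3-phenylpropanal).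
5. Ring order: the four-membered ring first (step 6), then its expansion by two carbons to the only carbocycle that has to be made (step 8); the benzene ring is bought.

Key step: step 8

Remark on the chemistry: helilupolone is an enolised β-triketone without a stereocenter, and the drawn structure is taken as one of its equilibrating tautomers. The intermediates that carry the silyloxy- or hydroxy-bearing side-chain carbon are used as racemates.

**Route**

Step 1
Reactants: 1 diethyl malonate; 2 prenyl bromide (1-bromo-3-methylbut-2-ene)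
Product: 4 diethyl 2,2-bis(3-methylbut-2-en-1-yl)malonate, via monoprenyl malonate 3 (not isolated)
Conditions: NaH (2.2 equiv), 2 (2.3 equiv), THF/DMF, 0 °C → rt
Reagents that add atoms: none
Why: Two successive SN2 alkylations of the sodium malonate enolate at the unhindered primary allylic bromide (malonic ester synthesis) should give the dialkylated diester; no stereocenter is formed.

Step 2
Reactants: 4 diethyl 2,2-bis(3-methylbut-2-en-1-yl)malonate
Product: 5 2,2-bis(3-methylbut-2-en-1-yl)malonic acid
Conditions: KOH (6 equiv), EtOH/H2O, reflux; then 1 M HCl, 0 °C, to pH 2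
Reagents that add atoms: potassium hydroxide, [K+].[OH-]
Why: Saponification of the hindered geminal diester with excess hydroxide should give the dicarboxylate, and cold, brief acidification should free the diacid without lactonization onto the prenyl double bonds.

Step 3
Reactants: 5 2,2-bis(3-methylbut-2-en-1-yl)malonic acid
Product: 6 5-methyl-2-(3-methylbut-2-en-1-yl)hex-4-enoic acid
Conditions: pyridine, 115 °C
Reagents that add atoms: none
Why: Thermal decarboxylation of the geminal diacid through its six-membered hydrogen-bonded transition state (last stage of the malonic ester synthesis) should give the monoacid, with pyridine buffering the medium so that the prenyl groups do not lactonize.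

Step 4
Reactants: 6 5-methyl-2-(3-methylbut-2-en-1-yl)hex-4-enoic acid
Product: 7 5-methyl-2-(3-methylbut-2-en-1-yl)hex-4-enoyl chloride
Conditions: (COCl)2, DMF (cat.), CH2Cl2, 0 °C → rt; volatiles removed in vacuo
Reagents that add atoms: oxalyl chloride, O=C(Cl)C(=O)Cl
Why: Acid chloride formation through the chloroiminium species made catalytically from DMF and oxalyl chloride should be clean at 0 °C, where the gaseous by-products leave before HCl can add to the trisubstituted alkenes.

Step 5
Reactants: 8 ethoxyacetylene; 2 prenyl bromide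
Product: 10 1-ethoxy-5-methylhex-4-en-1-yne, via ethoxyethynylmagnesium bromide 9 (not isolated)
Conditions: EtMgBr, THF, 0 °C → rt; then CuBr·SMe2 (5 mol %), 2, 0 °C → rt
Reagents that add atoms: none
Why: Deprotonation of the terminal ynol ether by the Grignard reagent gives the alkynylmagnesium bromide, and its coupling with the allylic bromide under catalysis by monovalent copper (the standard 1,4-enyne synthesis from alkynyl Grignard reagents and allylic halides) should take place at the unhindered primary carbon of prenyl bromide, not at the fully substituted γ-carbon, to give the linear prenyl alkyne; no stereocenter is formed.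

Step 6
Reactants: 7 5-methyl-2-(3-methylbut-2-en-1-yl)hex-4-enoyl chloride; 10 1-ethoxy-5-methylhex-4-en-1-yne
Product: 12 3-ethoxy-2,4,4-tris(3-methylbut-2-en-1-yl)cyclobut-2-en-1-one, via diprenylketene 11 (not isolated)
Conditions: 10 (1.3 equiv), Et3N, CH2Cl2, 0 °C → rt, slow addition of 7
Reagents that add atoms: none
Why: Dehydrochlorination gives the dialkylketene, which should undergo the thermal [2+2] ketene–ynol ether cycloaddition with the nucleophilic alkyne carbon (remote from oxygen) bonding to the ketene carbonyl carbon, so that the ethoxy group ends at C3 and the gem-diprenyl carbon at C4 of a cyclobutenone that cannot tautomerize.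

Step 7
Reactants: 8 ethoxyacetylene; 13 3-phenylpropanal
Product: 16 triethyl[(1-ethoxy-5-phenylpent-1-yn-3-yl)oxy]silane (racemic), via lithium ethoxyacetylide 14 (not isolated), via lithium alkoxide 15 (not isolated)
Conditions: n-BuLi, THF, –78 °C; 13; then Et3SiCl, –78 → 0 °C; Et3N-buffered work-up
Reagents that add atoms: chlorotriethylsilane, CC[Si](Cl)(CC)CC
Why: 1,2-Addition of the lithium acetylide to the aldehyde and in-flask O-silylation of the lithium alkoxide should give the protected propargylic alcohol without isolation of the acid-sensitive free carbinol; the new carbinol stereocenter is formed without control (racemic) and is removed by oxidation in step 10.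

Step 8
Reactants: 12 3-ethoxy-2,4,4-tris(3-methylbut-2-en-1-yl)cyclobut-2-en-1-one; 16 triethyl[(1-ethoxy-5-phenylpent-1-yn-3-yl)oxy]silane
Product: 20 3,5-diethoxy-4,6,6-tris(3-methylbut-2-en-1-yl)-2-[3-phenyl-1-(triethylsilyloxy)propyl]cyclohexa-2,4-dien-1-one (racemic), via vinylketene 17 (not isolated), via alkenylcyclobutenone 18 (not isolated), via dienylketene 19 (not isolated)
Conditions: 16 (2.5 equiv), toluene (1 M), 85 °C, sealed tube, argon
Reagents that add atoms: none
Why: Heating opens the strained cyclobutenone 12 by 4π-electrocyclic cleavage of its bond between the carbonyl carbon and the gem-diprenyl carbon to vinylketene 17, whose ketene C=C undergoes a regioselective [2+2] cycloaddition with ynol ether 16 (the alkyne carbon remote from oxygen adds to the ketene carbonyl carbon and forms C1–C2, the oxygen-stabilized carbon then closes onto the ketene α-carbon and forms C3–C4) to give 18, which opens by a second 4π-electrocyclic reaction to dienylketene 19. The closest known reaction type is the Danheiser benzannulation of cyclobutenones with alkoxyalkynes, in the blocked variant in which a 4,4-dialkyl-3-alkoxycyclobutenone and an alkoxyalkyne stop at the 3,5-dialkoxy-6,6-dialkylcyclohexa-2,4-dienone. The only ring closed is the six-membered carbocycle, by 6π-electrocyclization of 19 (a hexatriene whose one terminus is the ketene carbon and whose other terminus is the diprenyl-substituted carbon, which re-forms C1–C6); the four-membered rings of 12 and 18 are temporary, and their strain drives the sequence. No stereocenter of the target is created (C6 carries two identical prenyl groups), the quaternary center of 18 is lost on ring opening, and the silyloxy-bearing carbon is carried as a racemate until step 10. The step needs regioselectivity in the [2+2] event, which the polarization of the ynol ether secures, and it needs intermolecular capture of 17 to outrun intramolecular ketene–prenyl cycloaddition and retro-ene loss of ethylene from 16, which the excess of the electron-rich alkyne, the high concentration, the moderate temperature and the reversible reclosure of unreacted 17 to 12 are expected to secure. The double-bond isomer of 19 that cannot cyclize should return to 18, so that both isomers funnel to 20.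

Step 9
Reactants: 20 3,5-diethoxy-4,6,6-tris(3-methylbut-2-en-1-yl)-2-[3-phenyl-1-(triethylsilyloxy)propyl]cyclohexa-2,4-dien-1-one
Product: 21 3,5-diethoxy-2-(1-hydroxy-3-phenylpropyl)-4,6,6-tris(3-methylbut-2-en-1-yl)cyclohexa-2,4-dien-1-one (racemic)
Conditions: n-Bu4NF, AcOH, THF, 0 °C
Reagents that add atoms: none
Why: Fluoride attacks silicon and cleaves the Si–O bond (silyl ether deprotection), while the acetic acid buffer keeps the medium near neutral so that the vinylogous ester groups and the dienone are untouched.

Step 10
Reactants: 21 3,5-diethoxy-2-(1-hydroxy-3-phenylpropyl)-4,6,6-tris(3-methylbut-2-en-1-yl)cyclohexa-2,4-dien-1-one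
Product: 22 3,5-diethoxy-4,6,6-tris(3-methylbut-2-en-1-yl)-2-(3-phenylpropanoyl)cyclohexa-2,4-dien-1-one
Conditions: Dess–Martin periodinane, pyridine, CH2Cl2, 0 °C → rt
Reagents that add atoms: none
Why: Dess–Martin oxidation of the secondary, allylic-type alcohol under pyridine-buffered, non-aqueous conditions should give the 2-acyl dienone without hydrolysis of the enol ethers; the carbinol stereocenter disappears.

Step 11
Reactants: 22 3,5-diethoxy-4,6,6-tris(3-methylbut-2-en-1-yl)-2-(3-phenylpropanoyl)cyclohexa-2,4-dien-1-one
Product: 24 helilupolone (3,5-dihydroxy-4,6,6-tris(3-methylbut-2-en-1-yl)-2-(3-phenylpropanoyl)cyclohexa-2,4-dien-1-one), via monoethyl ether 23 (not isolated)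
Conditions: 1 M aq. HCl, THF, rt
Reagents that add atoms: water, O
Why: Both ethoxy groups are vinylogous esters of the ring and side-chain carbonyls, so O-protonation, addition of water at C3 and C5 and loss of ethanol (vinylogous ester hydrolysis) should unveil the enolised β-triketone, the dilute acid at room temperature being too weak to protonate the prenyl double bonds.

**Compound list**

1 | diethyl malonate | CCOC(=O)CC(=O)OCC | starting material
2 | prenyl bromide (1-bromo-3-methylbut-2-ene) | CC(C)=CCBr | starting material
3 | diethyl 2-(3-methylbut-2-en-1-yl)malonate; not isolated | CCOC(=O)C(CC=C(C)C)C(=O)OCC | intermediate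
4 | diethyl 2,2-bis(3-methylbut-2-en-1-yl)malonate | CCOC(=O)C(CC=C(C)C)(CC=C(C)C)C(=O)OCC | intermediate
5 | 2,2-bis(3-methylbut-2-en-1-yl)malonic acid | OC(=O)C(CC=C(C)C)(CC=C(C)C)C(=O)O | intermediate
6 | 5-methyl-2-(3-methylbut-2-en-1-yl)hex-4-enoic acid | CC(C)=CCC(CC=C(C)C)C(=O)O | intermediate
7 | 5-methyl-2-(3-methylbut-2-en-1-yl)hex-4-enoyl chloride | CC(C)=CCC(CC=C(C)C)C(=O)Cl | intermediate
8 | ethoxyacetylene (ethoxyethyne) | CCOC#C | starting material
9 | ethoxyethynylmagnesium bromide; not isolated | CCOC#C[Mg]Br | intermediate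
10 | 1-ethoxy-5-methylhex-4-en-1-yne | CCOC#CCC=C(C)C | intermediate
11 | bis(3-methylbut-2-en-1-yl)ketene (diprenylketene); not isolated | CC(C)=CCC(CC=C(C)C)=C=O | intermediate
12 | 3-ethoxy-2,4,4-tris(3-methylbut-2-en-1-yl)cyclobut-2-en-1-one | CCOC1=C(CC=C(C)C)C(=O)C1(CC=C(C)C)CC=C(C)C | intermediate
13 | 3-phenylpropanal | O=CCCc1ccccc1 | starting material
14 | lithium ethoxyacetylide; not isolated | [Li]C#COCC | intermediate
15 | lithium 1-ethoxy-5-phenylpent-1-yn-3-olate (racemic); not isolated | [Li]OC(C#COCC)CCc1ccccc1 | intermediate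
16 | triethyl[(1-ethoxy-5-phenylpent-1-yn-3-yl)oxy]silane (racemic) | CCOC#CC(O[Si](CC)(CC)CC)CCc1ccccc1 | intermediate
17 | 3-ethoxy-7-methyl-2,4-bis(3-methylbut-2-en-1-yl)octa-1,3,6-trien-1-one (vinylketene); not isolated | O=C=C(CC=C(C)C)C(OCC)=C(CC=C(C)C)CC=C(C)C | intermediate
18 | 3-ethoxy-4-[1-ethoxy-5-methyl-2-(3-methylbut-2-en-1-yl)hexa-1,4-dien-1-yl]-4-(3-methylbut-2-en-1-yl)-2-[3-phenyl-1-(triethylsilyloxy)propyl]cyclobut-2-en-1-one (mixture of diastereomers); not isolated | CCOC1=C(C(O[Si](CC)(CC)CC)CCc2ccccc2)C(=O)C1(CC=C(C)C)C(OCC)=C(CC=C(C)C)CC=C(C)C | intermediate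
19 | 3,5-diethoxy-9-methyl-4,6-bis(3-methylbut-2-en-1-yl)-2-[3-phenyl-1-(triethylsilyloxy)propyl]deca-1,3,5,8-tetraen-1-one (dienylketene, drawn as the isomer with C2 and C5 cis on the 3,4-double bond, racemic); not isolated | O=C=C(C(O[Si](CC)(CC)CC)CCc1ccccc1)/C(OCC)=C(CC=C(C)C)\C(OCC)=C(CC=C(C)C)CC=C(C)C | intermediate
20 | 3,5-diethoxy-4,6,6-tris(3-methylbut-2-en-1-yl)-2-[3-phenyl-1-(triethylsilyloxy)propyl]cyclohexa-2,4-dien-1-one (racemic) | CCOC1=C(CC=C(C)C)C(OCC)=C(C(O[Si](CC)(CC)CC)CCc2ccccc2)C(=O)C1(CC=C(C)C)CC=C(C)C | intermediate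
21 | 3,5-diethoxy-2-(1-hydroxy-3-phenylpropyl)-4,6,6-tris(3-methylbut-2-en-1-yl)cyclohexa-2,4-dien-1-one (racemic) | CCOC1=C(CC=C(C)C)C(OCC)=C(C(O)CCc2ccccc2)C(=O)C1(CC=C(C)C)CC=C(C)C | intermediate
22 | 3,5-diethoxy-4,6,6-tris(3-methylbut-2-en-1-yl)-2-(3-phenylpropanoyl)cyclohexa-2,4-dien-1-one | CCOC1=C(CC=C(C)C)C(OCC)=C(C(=O)CCc2ccccc2)C(=O)C1(CC=C(C)C)CC=C(C)C | intermediate
23 | 5-ethoxy-3-hydroxy-4,6,6-tris(3-methylbut-2-en-1-yl)-2-(3-phenylpropanoyl)cyclohexa-2,4-dien-1-one; not isolated | CCOC1=C(CC=C(C)C)C(O)=C(C(=O)CCc2ccccc2)C(=O)C1(CC=C(C)C)CC=C(C)C | intermediate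
24 | helilupolone | CC(C)=CCC1=C(O)C(CC=C(C)C)(CC=C(C)C)C(=O)C(C(=O)CCc2ccccc2)=C1O | target

**Step count and risks**

Total step count: 11. Longest linear sequence: 9 steps (steps 1, 2, 3, 4, 6, 8, 9, 10, 11).

The three steps most likely to fail:

Step 8. The intermolecular capture of the vinylketene by the hindered, internal ynol ether may be too slow, so that intramolecular cycloaddition of the ketene onto a prenyl double bond or retro-ene loss of ethylene from the ynol ether takes over. The fallback sets out from 12 and the unhindered, commercial ethoxyacetylene 8, moves the acyl group to the end and comes back at 24. Heating 12 with excess 8 in toluene at 85 °C in a sealed tube should pass through 17, the alkenylcyclobutenone 3-ethoxy-4-[1-ethoxy-5-methyl-2-(3-methylbut-2-en-1-yl)hexa-1,4-dien-1-yl]-4-(3-methylbut-2-en-1-yl)cyclobut-2-en-1-one F1 (not isolated) and the dienylketene 3,5-diethoxy-9-methyl-4,6-bis(3-methylbut-2-en-1-yl)deca-1,3,5,8-tetraen-1-one F2 (not isolated) to 3,5-diethoxy-4,6,6-tris(3-methylbut-2-en-1-yl)cyclohexa-2,4-dien-1-one F3. Hydrolysis with 1 M aq. HCl in THF should give 3,5-dihydroxy-4,6,6-tris(3-methylbut-2-en-1-yl)cyclohexa-2,4-dien-1-one F4. Treatment of F4 with 3-phenylpropanoic acid, DCC and DMAP in CH2Cl2 should acylate an enol oxygen to the enol ester 5-hydroxy-4,4,6-tris(3-methylbut-2-en-1-yl)-3-oxocyclohexa-1,5-dien-1-yl 3-phenylpropanoate F5 (not isolated), which DMAP should rearrange by O-to-C acyl shift onto the unsubstituted C2 to give 24.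

Step 6. Dehydrochlorination of the α,α-disubstituted acid chloride and capture of the ketene by the internal ynol ether may both be slow, so that ketene dimerization or acylation pathways consume the material. The fallback sets out from 7 and 8 and comes back at 12. With Et3N in CH2Cl2 the ketene 11 should be captured by the more reactive terminal ynol ether to give 3-ethoxy-4,4-bis(3-methylbut-2-en-1-yl)cyclobut-2-en-1-one F6. Iodination at the nucleophilic C2 of the vinylogous ester with N-iodosuccinimide in MeCN at 0 °C should give 3-ethoxy-2-iodo-4,4-bis(3-methylbut-2-en-1-yl)cyclobut-2-en-1-one F7. Stille coupling of F7 with tributyl(3-methylbut-2-en-1-yl)stannane, Pd(PPh3)4 (zerovalent palladium) and CuI in DMF at 50 °C should install the third prenyl group and return to 12.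

Step 11. Acid-mediated cyclization of prenyl groups onto the enol oxygens may compete with the slow hydrolysis of the enol ether that is flanked by the quaternary carbon. The fallback sets out from 22 and comes back at 24, and it cleaves the O–ethyl bonds at the ethyl carbon instead of at the ring carbon. Iodotrimethylsilane with hexamethyldisilazane as acid scavenger in CH2Cl2, 0 °C → rt, should silylate the carbonyl oxygens and dealkylate both ethyl groups by SN2 attack of iodide, giving the bis(silyl enol ether) 4,6,6-tris(3-methylbut-2-en-1-yl)-2-(3-phenylpropanoyl)-3,5-bis(trimethylsilyloxy)cyclohexa-2,4-dien-1-one F8 (not isolated). Work-up with aqueous NaHCO3 should then release 24.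

**Further compounds**

F1 | step 8 | 3-ethoxy-4-[1-ethoxy-5-methyl-2-(3-methylbut-2-en-1-yl)hexa-1,4-dien-1-yl]-4-(3-methylbut-2-en-1-yl)cyclobut-2-en-1-one (racemic) | CCOC1=CC(=O)C1(CC=C(C)C)C(OCC)=C(CC=C(C)C)CC=C(C)C
F2 | step 8 | 3,5-diethoxy-9-methyl-4,6-bis(3-methylbut-2-en-1-yl)deca-1,3,5,8-tetraen-1-one (isomer with C2 and C5 cis on the 3,4-double bond) | O=C=C/C(OCC)=C(CC=C(C)C)\C(OCC)=C(CC=C(C)C)CC=C(C)C
F3 | step 8 | 3,5-diethoxy-4,6,6-tris(3-methylbut-2-en-1-yl)cyclohexa-2,4-dien-1-one | CCOC1=CC(=O)C(CC=C(C)C)(CC=C(C)C)C(OCC)=C1CC=C(C)C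
F4 | step 8 | 3,5-dihydroxy-4,6,6-tris(3-methylbut-2-en-1-yl)cyclohexa-2,4-dien-1-one | OC1=CC(=O)C(CC=C(C)C)(CC=C(C)C)C(O)=C1CC=C(C)C
F5 | step 8 | 5-hydroxy-4,4,6-tris(3-methylbut-2-en-1-yl)-3-oxocyclohexa-1,5-dien-1-yl 3-phenylpropanoate | O=C(CCc1ccccc1)OC1=CC(=O)C(CC=C(C)C)(CC=C(C)C)C(O)=C1CC=C(C)C
F6 | step 6 | 3-ethoxy-4,4-bis(3-methylbut-2-en-1-yl)cyclobut-2-en-1-one | CCOC1=CC(=O)C1(CC=C(C)C)CC=C(C)C
F7 | step 6 | 3-ethoxy-2-iodo-4,4-bis(3-methylbut-2-en-1-yl)cyclobut-2-en-1-one | CCOC1=C(I)C(=O)C1(CC=C(C)C)CC=C(C)C
F8 | step 11 | 4,6,6-tris(3-methylbut-2-en-1-yl)-2-(3-phenylpropanoyl)-3,5-bis(trimethylsilyloxy)cyclohexa-2,4-dien-1-one | C[Si](C)(C)OC1=C(CC=C(C)C)C(O[Si](C)(C)C)=C(C(=O)CCc2ccccc2)C(=O)C1(CC=C(C)C)CC=C(C)C
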